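**Plan**
Retrosynthesis: once the protecting groups are removed, one skeletal bond is cut, the biaryl bond from C6' (ring B, upper unit) to C8 (ring A, lower unit). Both halves are then (+)-catechin.
Enabling feature: ring B of the upper unit is a catechol, two electrons away from an o-quinone whose only free enone β-carbon is C6'. Ring A of the lower unit is a phloroglucinol-type arene whose most accessible nucleophilic carbon is C8, so the bond can be made as in the presumed biosynthesis.
Forward: no ring is built, since all six rings come with (+)-catechin. Upper half: catechol ketal on, benzyl carbonates on O3/O5/O7 (they mute ring A), ketal off. Lower half: four benzyl ethers (they shield ring B from oxidation and C6 from attack).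
Oxidation of the upper half to the o-quinone and Lewis-acid-catalysed addition of the lower half join the monomers. One hydrogenolysis then removes all seven helper groups.
Stereochemistry: C2 (R) and C3 (S) of both units come from the chiral pool and are never touched. No stereocentre is created.

Key step: step 5

Assumption: the target string defines no configuration for the C6'–C8 axis, so the axis is left uncontrolled, and any rotamers or atropisomers of 7 are carried together into the last step.

Step 1
Reactants: 1 (+)-catechin
Product: 2 3',4'-O-diphenylmethylene-(+)-catechin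
Conditions: Ph2CCl2, K2CO3, MeCN, rt, Ar
Reagents that add atoms: dichlorodiphenylmethane, ClC(Cl)(c1ccccc1)c1ccccc1
Why: Ketalisation by double O-alkylation of the gem-dichloride, in which only the vicinal O3'/O4' pair can close the five-membered 1,3-benzodioxole, a singly attached phenol gives an α-chloro ether that reverts on work-up, and C2 and C3 take no part.

Step 2
Reactants: 2 3',4'-O-diphenylmethylene-(+)-catechin
Product: 3 3,5,7-tris-O-(benzyloxycarbonyl)-3',4'-O-diphenylmethylene-(+)-catechin
Conditions: CbzCl, Et3N, DMAP (cat.), THF, 0 °C to rt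
Reagents that add atoms: benzyl chloroformate (CbzCl), O=C(Cl)OCc1ccccc1
Why: DMAP-catalysed acyl transfer (carbonate formation) caps the two ring A phenols and the C3 alcohol, and with O4' tied in the ketal the base-induced ring-opening epimerisation at C2 is not available.

Step 3
Reactants: 3 3,5,7-tris-O-(benzyloxycarbonyl)-3',4'-O-diphenylmethylene-(+)-catechin
Product: 4 3,5,7-tris-O-(benzyloxycarbonyl)-(+)-catechin (free 3',4'-catechol)
Conditions: TFA/H2O (9:1), CH2Cl2, 0 °C to rt
Reagents that add atoms: none
Why: Acid-catalysed ketal hydrolysis runs through the diphenyl-stabilised oxocarbenium ion, which forms far more easily than any cation from the TFA-stable benzyl carbonates, and the electron-withdrawing 3-O-carbonate disfavours ionisation at C2.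

Step 4
Reactants: 1 (+)-catechin
Product: 5 5,7,3',4'-tetra-O-benzyl-(+)-catechin (free 3-OH)
Conditions: BnBr, K2CO3, DMF, 0 °C to rt, Ar
Reagents that add atoms: benzyl bromide, BrCc1ccccc1
Why: In this Williamson ether synthesis K2CO3 deprotonates only the four phenols, so the aliphatic 3-OH stays free and the stereocentres are not involved.

Step 5
Reactants: 4 3,5,7-tris-O-(benzyloxycarbonyl)-(+)-catechin; 5 5,7,3',4'-tetra-O-benzyl-(+)-catechin
Product: 7 3,5,7-tris-O-(benzyloxycarbonyl)-(+)-catechin-(6'→8)-5,7,3',4'-tetra-O-benzyl-(+)-catechin, via o-quinone 6 (not isolated)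
Conditions: Ag2O, Na2SO4, CH2Cl2, 0 °C, dark, filtration under Ar; filtrate added to 5 (1.5 equiv), Sc(OTf)3 (20 mol %), 4 Å MS, CH2Cl2/MeCN, −40 °C
Reagents that add atoms: none
Why: Proposed new method: Sc(OTf)3 chelates the two carbonyl oxygens of o-quinone 6 and raises its electrophilicity until the trialkoxyarene ring A of 5 can add through C8 to C6' in a Friedel-Crafts-type 1,4-addition (direct polar attack, or electron transfer and collapse of the radical pair, lead to the same sigma complex), after which loss of H8 and enolisation restore both arenes and return ring B as a catechol. The closest known reaction types are the acid-catalysed arylation of p-quinones by 1,3,5-trialkoxybenzenes and the uncatalysed addition of the free phloroglucinol-type ring A of a flavan-3-ol to a flavan-3-ol o-quinone, the presumed biosynthesis of this bond; what is new is an aryl ether as the nucleophile toward such an o-quinone under Lewis acid catalysis. No ring is closed and no stereocentre is formed: only the biaryl axis arises, left uncontrolled, and C2 and C3 of both units stay untouched as long as the addition outruns tautomerisation of 6 to its quinone methide, hence the low temperature and the catalyst. Site selectivity in 6 is secured because C6' is the only unsubstituted beta-carbon of its two enone units, the other one (C1') carrying C2 and offering no way back to an arene. Site selectivity in 5 is secured because C6 lies between two freely rotating benzyloxy groups whereas C8 has the tied-back ring oxygen O1 on one side, the bias that also sends bromination and C4-cation capture of this ether to C8. Chemoselectivity is secured by the helpers: the carbonates mute ring A of 6 against self-coupling, the benzyl ethers keep ring B of 5 out of redox exchange, and the benzyl group on O7 closes the path by which free-phenol dimers are oxidised further and cyclise.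

Step 6
Reactants: 7 3,5,7-tris-O-(benzyloxycarbonyl)-(+)-catechin-(6'→8)-5,7,3',4'-tetra-O-benzyl-(+)-catechin
Product: 8 (+)-catechin-(6'→8)-(+)-catechin (target)
Conditions: H2 (1 atm), Pd(OH)2/C, THF/MeOH/H2O, rt; filtration under Ar
Reagents that add atoms: none
Why: Heterogeneous hydrogenolysis cleaves the four benzyl ethers and the three benzyl carbonates (the latter with loss of CO2) under neutral conditions, the usual last step for benzylated flavan-3-ol oligomers, and leaves C2 and C3 untouched.

**Compound list**
1 | (+)-catechin, (2R,3S)-2-(3,4-dihydroxyphenyl)chroman-3,5,7-triol | Oc1cc(O)c2c(c1)O[C@H](c1ccc(O)c(O)c1)[C@@H](O)C2 | starting material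
2 | 3',4'-O-diphenylmethylene-(+)-catechin, (2R,3S)-2-(2,2-diphenyl-1,3-benzodioxol-5-yl)chroman-3,5,7-triol | Oc1cc(O)c2c(c1)O[C@H](c1ccc3OC(c4ccccc4)(c4ccccc4)Oc3c1)[C@@H](O)C2 | intermediate
3 | (2R,3S)-3,5,7-tris-O-(benzyloxycarbonyl)-3',4'-O-diphenylmethylene-catechin | O=C(OCc1ccccc1)Oc1cc(OC(=O)OCc2ccccc2)c2c(c1)O[C@H](c1ccc3OC(c4ccccc4)(c4ccccc4)Oc3c1)[C@@H](OC(=O)OCc1ccccc1)C2 | intermediate
4 | (2R,3S)-3,5,7-tris-O-(benzyloxycarbonyl)-catechin, ring B a free catechol | O=C(OCc1ccccc1)Oc1cc(OC(=O)OCc2ccccc2)c2c(c1)O[C@H](c1ccc(O)c(O)c1)[C@@H](OC(=O)OCc1ccccc1)C2 | intermediate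
5 | (2R,3S)-5,7,3',4'-tetra-O-benzyl-catechin, 3-OH free | C(c1ccccc1)Oc1cc(OCc2ccccc2)c2c(c1)O[C@H](c1ccc(OCc3ccccc3)c(OCc3ccccc3)c1)[C@@H](O)C2 | intermediate
6 | ring B o-quinone of 4, 4-[(2R,3S)-3,5,7-tris(benzyloxycarbonyloxy)chroman-2-yl]cyclohexa-3,5-diene-1,2-dione | O=C(OCc1ccccc1)Oc1cc(OC(=O)OCc2ccccc2)c2c(c1)O[C@H](C1=CC(=O)C(=O)C=C1)[C@@H](OC(=O)OCc1ccccc1)C2 | intermediate
7 | protected dimer: upper unit 3,5,7-tris-O-Cbz-(2R,3S)-catechin with free 3',4'-catechol, joined through C6' to C8 of 5,7,3',4'-tetra-O-benzyl-(2R,3S)-catechin | O=C(OCc1ccccc1)Oc1cc(OC(=O)OCc2ccccc2)c2c(c1)O[C@H](c1cc(O)c(O)cc1-c1c(OCc3ccccc3)cc(OCc3ccccc3)c3c1O[C@H](c1ccc(OCc4ccccc4)c(OCc4ccccc4)c1)[C@@H](O)C3)[C@@H](OC(=O)OCc1ccccc1)C2 | intermediate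
8 | (+)-catechin-(6'→8)-(+)-catechin, (2R,3S)-2-{2-[(2R,3S)-2-(3,4-dihydroxyphenyl)-3,5,7-trihydroxychroman-8-yl]-4,5-dihydroxyphenyl}chroman-3,5,7-triol | Oc1cc(O)c2c(c1)O[C@H](c1cc(O)c(O)cc1-c1c(O)cc(O)c3c1O[C@H](c1ccc(O)c(O)c1)[C@@H](O)C3)[C@@H](O)C2 | target

Total step count: 6
Longest linear sequence: 5 steps (steps 1, 2, 3, 5, 6)

**Steps most likely to fail**

**Step 5.**
- What may go wrong: the aryl ether may add too slowly, so the quinone decays first.
  - It can tautomerise to the quinone methide, which would erase the configuration at C2.
  - It can undergo redox exchange with the product, which a reductive wash would reverse because O7 is blocked.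
  - It can be attacked at the less crowded C5'.
- Fallback: known chemistry is used, setting out from 4 and 2 and coming back at 8.
  - Quinone 6 is made from 4 with Ag2O as before. Its filtrate is run slowly into an excess of ketal 2 in MeCN/aqueous acetate buffer (pH about 4) at 0 °C.
  - The free phloroglucinol-type ring A of 2 adds to flavan-3-ol o-quinones without a catalyst, so activation moves from the electrophile to the nucleophile.
  - This should give 3,5,7-tris-O-Cbz-(+)-catechin-(6'→8)-3',4'-O-diphenylmethylene-(+)-catechin F1.
  - Attack through C6 is no longer excluded by flanking benzyl ethers, so that isomer would have to be removed by chromatography.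
  - Hydrogenolysis of F1 under the conditions of step 6 removes carbonates and ketal together and gives 8.

**Step 3.**
- What may go wrong: acid may ionise the benzylic C2–O1 bond, causing epimerisation at C2 or opening of ring C. Carbonates may also be partly lost during ketal hydrolysis.
- Fallback: it sets out from 1 and comes back at 4.
  - tBu2Si(OTf)2, 2,6-lutidine, DMF, 0 °C should tie only the catechol, the one diol able to close a five-membered ring. This gives 3',4'-O-(di-tert-butylsilylene)-(+)-catechin F2.
  - CbzCl/Et3N/DMAP as in step 2 gives 3,5,7-tris-O-Cbz-3',4'-O-(di-tert-butylsilylene)-(+)-catechin F3.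
  - HF·pyridine in THF at 0 °C then attacks silicon rather than carbon and frees 4 without any cation-forming acid.

**Step 6.**
- What may go wrong: benzyl groups near the crowded biaryl may be cleaved incompletely. The benzylic C2–O1 bonds may be opened by hydrogenolysis. The free polyphenol may be oxidised by air on the catalyst during filtration.
- Fallback: it sets out from 7 and comes back at 8.
  - The conditions are BCl3 with pentamethylbenzene as cation scavenger, CH2Cl2, −78 °C, then MeOH quench.
  - This is a non-reductive Lewis-acid debenzylation. It passes every benzyl group of the ethers and carbonates to the scavenger, and the carbonic half-esters lose CO2 on work-up.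
  - The fallback makes no new compound (F0).

**Further compounds**
F1 | step 5 | 3,5,7-tris-O-Cbz-(+)-catechin-(6'→8)-3',4'-O-diphenylmethylene-(+)-catechin | O=C(OCc1ccccc1)Oc1cc(OC(=O)OCc2ccccc2)c2c(c1)O[C@H](c1cc(O)c(O)cc1-c1c(O)cc(O)c3c1O[C@H](c1ccc4OC(c5ccccc5)(c5ccccc5)Oc4c1)[C@@H](O)C3)[C@@H](OC(=O)OCc1ccccc1)C2
F2 | step 3 | 3',4'-O-(di-tert-butylsilylene)-(+)-catechin | Oc1cc(O)c2c(c1)O[C@H](c1ccc3O[Si](C(C)(C)C)(C(C)(C)C)Oc3c1)[C@@H](O)C2
F3 | step 3 | 3,5,7-tris-O-Cbz-3',4'-O-(di-tert-butylsilylene)-(+)-catechin | O=C(OCc1ccccc1)Oc1cc(OC(=O)OCc2ccccc2)c2c(c1)O[C@H](c1ccc3O[Si](C(C)(C)C)(C(C)(C)C)Oc3c1)[C@@H](OC(=O)OCc1ccccc1)C2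
F0 | step 6 | none | none
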